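**Retrosynthetic overview**

1. Pyrrhoxanthin (34) is cut at the two sp2–sp2 single bonds that flank the γ-alkylidenebutenolide, C3–C(vinyl) and C8–C1'. This gives the epoxy vinylstannane 23, the trienylstannane 12 and the C8 dihalide 32; the polyene bond C8–C1' that unites the two halves is made last.
2. Enabling feature: in the lactone ring O1–C2(=O)–C3=C4–C5 with its exocyclic diene C5=C6–C7(CH3)=C8, C3 is the α-carbon and C8 the vinylogous terminus of the C2 carbonyl. Both can carry a halogen (C3–I, C8–Br) that Pd(0) tells apart, so one flask takes both end groups and leaves no protecting group to remove.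
3. Both cyclohexane rings come from (4R,6R)-actinol (1) through one enol triflate 4. Sonogashira coupling, Takai olefination and a bis-stannane extension give 12; carbonylation, reduction, Sharpless epoxidation and Cr(II) stannyl-olefination give 23.
4. Ring order: carbocycles preformed (chiral pool); oxirane closed in step 11; butenolide ring taken from furan-2(5H)-one, its Z-ylidene set in step 19; no ring is closed in the key step.

Key step: step 20

Assumption: (4R,6R)-actinol is taken as a purchasable chiral-pool ketone; C2–C8 denote the lactone numbering given above and C1' the stannylated carbon of 12.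

**Route**

Step 1
Reactants: 1 (4R,6R)-4-hydroxy-2,2,6-trimethylcyclohexan-1-one
Product: 2 (4R,6R)-4-[(tert-butyldimethylsilyl)oxy]-2,2,6-trimethylcyclohexan-1-one
Conditions: TBSCl, imidazole, DMF, rt
Reagents that add atoms: tert-butyldimethylsilyl chloride, CC(C)(C)[Si](C)(C)Cl
Why: Imidazole-promoted silylation of the unhindered secondary alcohol (TBS protection) should proceed cleanly and touches neither stereocentre.

Step 2
Reactants: 2 (4R,6R)-4-[(tert-butyldimethylsilyl)oxy]-2,2,6-trimethylcyclohexan-1-one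
Product: 4 (4R)-4-[(tert-butyldimethylsilyl)oxy]-2,6,6-trimethylcyclohex-1-en-1-yl trifluoromethanesulfonate, via lithium enolate 3 (not isolated)
Conditions: LDA, THF, -78 °C; then PhNTf2, -78 °C to rt
Reagents that add atoms: N-phenylbis(trifluoromethanesulfonimide), O=S(=O)(N(c1ccccc1)S(=O)(=O)C(F)(F)F)C(F)(F)F
Why: The ketone can enolise only toward C6 because C2 is quaternary, so deprotonation and O-triflation (enol triflate formation) should give a single tetrasubstituted triflate, erasing the C6 stereocentre that is no longer needed while the silyloxy-bearing carbon (R) is retained.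

Step 3
Reactants: 4 (4R)-4-[(tert-butyldimethylsilyl)oxy]-2,6,6-trimethylcyclohex-1-en-1-yl trifluoromethanesulfonate; 5 (2E)-3-methylpent-2-en-4-yn-1-ol
Product: 6 (2E)-5-{(4R)-4-[(tert-butyldimethylsilyl)oxy]-2,6,6-trimethylcyclohex-1-en-1-yl}-3-methylpent-2-en-4-yn-1-ol
Conditions: Pd(PPh3)4 (5 mol%), CuI (10 mol%), Et3N, DMF, 60 °C
Reagents that add atoms: none
Why: Sonogashira coupling of the cyclohexenyl triflate with the terminal enyne should install the ring–alkyne bond with retention of the E trisubstituted alkene, the free primary alcohol being tolerated.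

Step 4
Reactants: 6 (2E)-5-{(4R)-4-[(tert-butyldimethylsilyl)oxy]-2,6,6-trimethylcyclohex-1-en-1-yl}-3-methylpent-2-en-4-yn-1-ol
Product: 7 (1R)-4-[(3E)-5-hydroxy-3-methylpent-3-en-1-yn-1-yl]-3,5,5-trimethylcyclohex-3-en-1-ol
Conditions: TBAF, THF, rt
Reagents that add atoms: none
Why: Fluoride-mediated desilylation should free the ring alcohol at a stage where no base- or fluoride-sensitive group is present.

Step 5
Reactants: 7 (1R)-4-[(3E)-5-hydroxy-3-methylpent-3-en-1-yn-1-yl]-3,5,5-trimethylcyclohex-3-en-1-ol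
Product: 8 (2E)-5-[(4R)-4-hydroxy-2,6,6-trimethylcyclohex-1-en-1-yl]-3-methylpent-2-en-4-ynal
Conditions: activated MnO2, CH2Cl2, rt
Reagents that add atoms: none
Why: Chemoselective allylic oxidation with MnO2 should convert only the enyne-conjugated primary alcohol into the enal and leave the saturated secondary ring alcohol untouched.

Step 6
Reactants: 8 (2E)-5-[(4R)-4-hydroxy-2,6,6-trimethylcyclohex-1-en-1-yl]-3-methylpent-2-en-4-ynal
Product: 9 (1R)-3,5,5-trimethyl-4-[(3E)-3-methyl-5-oxopent-3-en-1-yn-1-yl]cyclohex-3-en-1-yl acetate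
Conditions: Ac2O, pyridine, DMAP (cat.), CH2Cl2, 0 °C to rt
Reagents that add atoms: acetic anhydride, CC(=O)OC(C)=O
Why: DMAP-catalysed acetylation should place the acetate of the target on the only remaining hydroxyl group.

Step 7
Reactants: 9 (1R)-3,5,5-trimethyl-4-[(3E)-3-methyl-5-oxopent-3-en-1-yn-1-yl]cyclohex-3-en-1-yl acetate
Product: 10 (1R)-4-[(3E,5E)-6-iodo-3-methylhexa-3,5-dien-1-yn-1-yl]-3,5,5-trimethylcyclohex-3-en-1-yl acetate
Conditions: CHI3, CrCl2, THF, 0 °C to rt, dark
Reagents that add atoms: iodoform, IC(I)I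
Why: Takai iodo-olefination should convert the enal into the E iodoalkene under non-basic conditions that spare the acetate and the enyne, the E geometry following from the anti addition–elimination of the gem-dichromium reagent.

Step 8
Reactants: 10 (1R)-4-[(3E,5E)-6-iodo-3-methylhexa-3,5-dien-1-yn-1-yl]-3,5,5-trimethylcyclohex-3-en-1-yl acetate; 11 (E)-1,2-bis(tributylstannyl)ethene
Product: 12 (1R)-3,5,5-trimethyl-4-[(3E,5E,7E)-3-methyl-8-(tributylstannyl)octa-3,5,7-trien-1-yn-1-yl]cyclohex-3-en-1-yl acetate
Conditions: 11 (3 equiv), PdCl2(MeCN)2 (5 mol%), DMF, rt, dark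
Reagents that add atoms: none
Why: Stille coupling of the dienyl iodide with an excess of the bis-stannane should stop after one C–Sn bond has reacted and extend the chain by an E CH=CH–SnBu3 unit with retention of all alkene geometries.

Step 9
Reactants: 4 (4R)-4-[(tert-butyldimethylsilyl)oxy]-2,6,6-trimethylcyclohex-1-en-1-yl trifluoromethanesulfonate
Product: 13 methyl (4R)-4-[(tert-butyldimethylsilyl)oxy]-2,6,6-trimethylcyclohex-1-ene-1-carboxylate
Conditions: CO (1 atm), Pd(OAc)2 (5 mol%), PPh3 (10 mol%), Et3N, MeOH/DMF, 60 °C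
Reagents that add atoms: carbon monoxide, [C-]#[O+]; methanol, CO
Why: Pd-catalysed methoxycarbonylation of the enol triflate (oxidative addition, CO insertion, methanolysis) should give the unsaturated ester.

Step 10
Reactants: 13 methyl (4R)-4-[(tert-butyldimethylsilyl)oxy]-2,6,6-trimethylcyclohex-1-ene-1-carboxylate
Product: 14 {(4R)-4-[(tert-butyldimethylsilyl)oxy]-2,6,6-trimethylcyclohex-1-en-1-yl}methanol
Conditions: DIBAL-H (2.5 equiv), CH2Cl2, -78 to 0 °C; Rochelle salt work-up
Reagents that add atoms: none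
Why: DIBAL-H should reduce the conjugated ester in 1,2-fashion to the allylic alcohol needed for directed epoxidation.

Step 11
Reactants: 14 {(4R)-4-[(tert-butyldimethylsilyl)oxy]-2,6,6-trimethylcyclohex-1-en-1-yl}methanol
Product: 15 {(1R,4S,6R)-4-[(tert-butyldimethylsilyl)oxy]-2,2,6-trimethyl-7-oxabicyclo[4.1.0]heptan-1-yl}methanol
Conditions: Ti(OiPr)4 (20 mol%), D-(-)-diethyl tartrate (25 mol%), t-BuOOH, 4 Å MS, CH2Cl2, -20 °C
Reagents that add atoms: tert-butyl hydroperoxide, CC(C)(C)OO
Why: Sharpless asymmetric epoxidation should deliver the oxygen under reagent control, D-(-)-tartrate being the enantiomer that places the oxirane on the ring face opposite to the silyloxy group, so that both quaternary oxirane stereocentres are set in the anti relation of the target.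

Step 12
Reactants: 15 {(1R,4S,6R)-4-[(tert-butyldimethylsilyl)oxy]-2,2,6-trimethyl-7-oxabicyclo[4.1.0]heptan-1-yl}methanol
Product: 16 (1S,4S,6R)-4-[(tert-butyldimethylsilyl)oxy]-2,2,6-trimethyl-7-oxabicyclo[4.1.0]heptane-1-carbaldehyde
Conditions: TPAP (5 mol%), NMO, 4 Å MS, CH2Cl2, rt
Reagents that add atoms: none
Why: Ley–Griffith oxidation is neutral and should give the non-enolisable α-epoxy aldehyde without opening the acid-sensitive oxirane.

Step 13
Reactants: 17 dibromomethane; 18 tributyltin chloride
Product: 20 tributyl(dibromomethyl)stannane, via dibromomethyllithium 19 (not isolated)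
Conditions: LDA, THF/Et2O, -95 °C; then Bu3SnCl, -95 °C to rt
Reagents that add atoms: none
Why: Low-temperature deprotonation of dibromomethane should give the carbenoid, which is trapped by substitution at tin before it decomposes.

Step 14
Reactants: 16 (1S,4S,6R)-4-[(tert-butyldimethylsilyl)oxy]-2,2,6-trimethyl-7-oxabicyclo[4.1.0]heptane-1-carbaldehyde; 20 tributyl(dibromomethyl)stannane
Product: 22 tributyl[(E)-2-{(1S,4S,6R)-4-[(tert-butyldimethylsilyl)oxy]-2,2,6-trimethyl-7-oxabicyclo[4.1.0]heptan-1-yl}ethenyl]stannane, via tributyl(diiodomethyl)stannane 21 (not isolated)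
Conditions: CrCl2 (8 equiv), LiI (4 equiv), DMF/THF, rt, dark
Reagents that add atoms: none
Why: Chromium(II)-mediated stannyl-olefination of the Takai type (after Br/I exchange by LiI) should convert the aldehyde directly into the E alkenylstannane under neutral conditions that spare the oxirane and the silyl ether.

Step 15
Reactants: 22 tributyl[(E)-2-{(1S,4S,6R)-4-[(tert-butyldimethylsilyl)oxy]-2,2,6-trimethyl-7-oxabicyclo[4.1.0]heptan-1-yl}ethenyl]stannane
Product: 23 tributyl[(E)-2-{(1S,4S,6R)-4-hydroxy-2,2,6-trimethyl-7-oxabicyclo[4.1.0]heptan-1-yl}ethenyl]stannane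
Conditions: TBAF, THF, rt
Reagents that add atoms: none
Why: Fluoride desilylation should free the secondary alcohol of the target before the union, the C–Sn bond, the oxirane and the alkene being inert to fluoride.

Step 16
Reactants: 24 prop-2-yn-1-ol
Product: 26 (2E)-3-bromo-2-methylprop-2-en-1-ol, via alkenylalane 25 (not isolated)
Conditions: Me3Al (3 equiv), Cp2ZrCl2 (0.3 equiv), CH2Cl2, 0 °C to rt; then NBS, THF, -30 to 0 °C
Reagents that add atoms: trimethylaluminium, C[Al](C)C; N-bromosuccinimide, O=C1CCC(=O)N1Br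
Why: Negishi zirconium-catalysed carboalumination should add methyl and aluminium syn across the alkyne with methyl at the internal carbon, and bromodealumination with retention should then give the E bromoalkene.

Step 17
Reactants: 26 (2E)-3-bromo-2-methylprop-2-en-1-ol
Product: 27 (2E)-3-bromo-2-methylprop-2-enal
Conditions: activated MnO2, CH2Cl2, rt; solution used directly
Reagents that add atoms: none
Why: Allylic oxidation with MnO2 should give the enal without isomerising the trisubstituted bromoalkene.

Step 18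
Reactants: 28 furan-2(5H)-one
Product: 29 3-iodofuran-2(5H)-one
Conditions: I2, pyridine/CH2Cl2, rt
Reagents that add atoms: iodine, II
Why: α-Iodination of the enoate by the iodine–pyridine addition–elimination sequence (conjugate addition of pyridine, iodination of the enolate, elimination) should place iodine at C3 of the butenolide.

Step 19
Reactants: 29 3-iodofuran-2(5H)-one; 27 (2E)-3-bromo-2-methylprop-2-enal
Product: 32 (5Z)-5-[(2E)-3-bromo-2-methylprop-2-en-1-ylidene]-3-iodofuran-2(5H)-one, via 3-iodo-2-silyloxyfuran 30 (not isolated), via aldol silyl ether 31 (not isolated)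
Conditions: TBSOTf, i-Pr2NEt, CH2Cl2, 0 °C; then 27, -78 to 0 °C; then DBU, 0 °C to rt
Reagents that add atoms: none
Why: Vinylogous Mukaiyama aldol addition of the silyloxyfuran through its C5 to the aldehyde followed by E1cB loss of silanol (one-pot butenolide aldol condensation) should give the γ-alkylidenebutenolide, the thermodynamically preferred Z isomer (lactone oxygen cis to C7) predominating and the E bromoalkene remaining untouched.

Step 20
Reactants: 32 (5Z)-5-[(2E)-3-bromo-2-methylprop-2-en-1-ylidene]-3-iodofuran-2(5H)-one; 23 tributyl[(E)-2-{(1S,4S,6R)-4-hydroxy-2,2,6-trimethyl-7-oxabicyclo[4.1.0]heptan-1-yl}ethenyl]stannane; 12 (1R)-3,5,5-trimethyl-4-[(3E,5E,7E)-3-methyl-8-(tributylstannyl)octa-3,5,7-trien-1-yn-1-yl]cyclohex-3-en-1-yl acetate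
Product: 34 pyrrhoxanthin, via right-half bromide 33 (not isolated)
Conditions: 32 (1.0 equiv), 23 (1.0 equiv), Pd2(dba)3·CHCl3 (5 mol%), AsPh3 (40 mol%), degassed NMP, BHT, dark, 25 °C; then 12 (1.2 equiv), 50 °C
Reagents that add atoms: none
Why: Two consecutive Stille cycles should run on one Pd(0)/AsPh3 catalyst: oxidative addition into the C3–I bond of 32 (the α-iodo-enoate position and the weakest C–X bond), Sn-to-Pd transmetalation of 23 and reductive elimination give bromide 33, and once 12 is added and the bath is warmed, oxidative addition into the C8–Br bond (the vinylogous β-position of the C2 carbonyl through C3=C4–C5=C6–C7=C8), transmetalation of 12 and reductive elimination forge the C8–C1' sp2–sp2 bond that unites the two halves. The closest known reaction types are halogen-differentiated sequential Stille couplings of iodo/bromo dihalides and Stille couplings of α-halobutenolides and (halomethylene)butenolides with alkenyl- and polyenylstannanes. No ring is closed and no stereocentre is created: the four stereocentres arrive set in 23 and 12, and every C=C geometry (E in both stannanes, 5Z and E in 32) is carried over because all three elementary steps at sp2 carbon are stereoretentive. The step needs site selectivity (C3–I before C8–Br) and tolerance of the free hydroxyl, the acetate, the oxirane and the alkyne; the first is secured by the I/Br difference reinforced by temperature and order of addition, the second by the neutral, base-free conditions and by the fully substituted allylic oxirane carbon, which should not ionise to a π-allyl complex. Because the alcohol of 23 is already free and the acetate of 12 is in place, the coupling product is the natural product itself.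

**Compound list**

1 | (4R,6R)-4-hydroxy-2,2,6-trimethylcyclohexan-1-one ((-)-actinol) | O[C@@H]1C[C@@H](C)C(=O)C(C)(C)C1 | starting material
2 | (4R,6R)-4-[(tert-butyldimethylsilyl)oxy]-2,2,6-trimethylcyclohexan-1-one | CC(C)(C)[Si](C)(C)O[C@@H]1C[C@@H](C)C(=O)C(C)(C)C1 | intermediate
3 | lithium (4R)-4-[(tert-butyldimethylsilyl)oxy]-2,6,6-trimethylcyclohex-1-en-1-olate | CC(C)(C)[Si](C)(C)O[C@@H]1CC(C)=C(O[Li])C(C)(C)C1 | intermediate
4 | (4R)-4-[(tert-butyldimethylsilyl)oxy]-2,6,6-trimethylcyclohex-1-en-1-yl trifluoromethanesulfonate | CC(C)(C)[Si](C)(C)O[C@@H]1CC(C)=C(OS(=O)(=O)C(F)(F)F)C(C)(C)C1 | intermediate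
5 | (2E)-3-methylpent-2-en-4-yn-1-ol | C#C/C(C)=C/CO | starting material
6 | (2E)-5-{(4R)-4-[(tert-butyldimethylsilyl)oxy]-2,6,6-trimethylcyclohex-1-en-1-yl}-3-methylpent-2-en-4-yn-1-ol | CC(C)(C)[Si](C)(C)O[C@@H]1CC(C)=C(C#C/C(C)=C/CO)C(C)(C)C1 | intermediate
7 | (1R)-4-[(3E)-5-hydroxy-3-methylpent-3-en-1-yn-1-yl]-3,5,5-trimethylcyclohex-3-en-1-ol | O[C@@H]1CC(C)=C(C#C/C(C)=C/CO)C(C)(C)C1 | intermediate
8 | (2E)-5-[(4R)-4-hydroxy-2,6,6-trimethylcyclohex-1-en-1-yl]-3-methylpent-2-en-4-ynal | O[C@@H]1CC(C)=C(C#C/C(C)=C/C=O)C(C)(C)C1 | intermediate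
9 | (1R)-3,5,5-trimethyl-4-[(3E)-3-methyl-5-oxopent-3-en-1-yn-1-yl]cyclohex-3-en-1-yl acetate | CC(=O)O[C@@H]1CC(C)=C(C#C/C(C)=C/C=O)C(C)(C)C1 | intermediate
10 | (1R)-4-[(3E,5E)-6-iodo-3-methylhexa-3,5-dien-1-yn-1-yl]-3,5,5-trimethylcyclohex-3-en-1-yl acetate | CC(=O)O[C@@H]1CC(C)=C(C#C/C(C)=C/C=C/I)C(C)(C)C1 | intermediate
11 | (E)-1,2-bis(tributylstannyl)ethene | CCCC[Sn](CCCC)(CCCC)/C=C/[Sn](CCCC)(CCCC)CCCC | starting material
12 | (1R)-3,5,5-trimethyl-4-[(3E,5E,7E)-3-methyl-8-(tributylstannyl)octa-3,5,7-trien-1-yn-1-yl]cyclohex-3-en-1-yl acetate | CC(=O)O[C@@H]1CC(C)=C(C#C/C(C)=C/C=C/C=C/[Sn](CCCC)(CCCC)CCCC)C(C)(C)C1 | intermediate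
13 | methyl (4R)-4-[(tert-butyldimethylsilyl)oxy]-2,6,6-trimethylcyclohex-1-ene-1-carboxylate | CC(C)(C)[Si](C)(C)O[C@@H]1CC(C)=C(C(=O)OC)C(C)(C)C1 | intermediate
14 | {(4R)-4-[(tert-butyldimethylsilyl)oxy]-2,6,6-trimethylcyclohex-1-en-1-yl}methanol | CC(C)(C)[Si](C)(C)O[C@@H]1CC(C)=C(CO)C(C)(C)C1 | intermediate
15 | {(1R,4S,6R)-4-[(tert-butyldimethylsilyl)oxy]-2,2,6-trimethyl-7-oxabicyclo[4.1.0]heptan-1-yl}methanol (oxirane anti to the silyloxy group) | OC[C@@]12O[C@]1(C)C[C@@H](O[Si](C)(C)C(C)(C)C)CC2(C)C | intermediate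
16 | (1S,4S,6R)-4-[(tert-butyldimethylsilyl)oxy]-2,2,6-trimethyl-7-oxabicyclo[4.1.0]heptane-1-carbaldehyde | O=C[C@@]12O[C@]1(C)C[C@@H](O[Si](C)(C)C(C)(C)C)CC2(C)C | intermediate
17 | dibromomethane | BrCBr | starting material
18 | tributyltin chloride | CCCC[Sn](Cl)(CCCC)CCCC | starting material
19 | dibromomethyllithium | [Li]C(Br)Br | intermediate
20 | tributyl(dibromomethyl)stannane | CCCC[Sn](CCCC)(CCCC)C(Br)Br | intermediate
21 | tributyl(diiodomethyl)stannane | CCCC[Sn](CCCC)(CCCC)C(I)I | intermediate
22 | tributyl[(E)-2-{(1S,4S,6R)-4-[(tert-butyldimethylsilyl)oxy]-2,2,6-trimethyl-7-oxabicyclo[4.1.0]heptan-1-yl}ethenyl]stannane | CCCC[Sn](CCCC)(CCCC)/C=C/[C@@]12O[C@]1(C)C[C@@H](O[Si](C)(C)C(C)(C)C)CC2(C)C | intermediate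
23 | tributyl[(E)-2-{(1S,4S,6R)-4-hydroxy-2,2,6-trimethyl-7-oxabicyclo[4.1.0]heptan-1-yl}ethenyl]stannane | CCCC[Sn](CCCC)(CCCC)/C=C/[C@@]12O[C@]1(C)C[C@@H](O)CC2(C)C | intermediate
24 | prop-2-yn-1-ol | C#CCO | starting material
25 | dimethyl{(1E)-3-[(dimethylalumanyl)oxy]-2-methylprop-1-en-1-yl}alumane | C[Al](C)OC/C(C)=C/[Al](C)C | intermediate
26 | (2E)-3-bromo-2-methylprop-2-en-1-ol | OC/C(C)=C/Br | intermediate
27 | (2E)-3-bromo-2-methylprop-2-enal | O=C/C(C)=C/Br | intermediate
28 | furan-2(5H)-one | O=C1OCC=C1 | starting material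
29 | 3-iodofuran-2(5H)-one | O=C1OCC=C1I | intermediate
30 | tert-butyl[(3-iodofuran-2-yl)oxy]dimethylsilane | CC(C)(C)[Si](C)(C)Oc1occc1I | intermediate
31 | 5-{(2E)-3-bromo-1-[(tert-butyldimethylsilyl)oxy]-2-methylprop-2-en-1-yl}-3-iodofuran-2(5H)-one (mixture of diastereomers) | CC(C)(C)[Si](C)(C)OC(/C(C)=C/Br)C1OC(=O)C(I)=C1 | intermediate
32 | (5Z)-5-[(2E)-3-bromo-2-methylprop-2-en-1-ylidene]-3-iodofuran-2(5H)-one | Br/C=C(C)/C=C1C=C(I)C(=O)O/1 | intermediate
33 | (5Z)-5-[(2E)-3-bromo-2-methylprop-2-en-1-ylidene]-3-[(E)-2-{(1S,4S,6R)-4-hydroxy-2,2,6-trimethyl-7-oxabicyclo[4.1.0]heptan-1-yl}ethenyl]furan-2(5H)-one | Br/C=C(C)/C=C1C=C(/C=C/[C@@]23O[C@]2(C)C[C@@H](O)CC3(C)C)C(=O)O/1 | intermediate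
34 | pyrrhoxanthin (CNP0337675.1) | CC(=O)O[C@@H]1CC(C)=C(C#C/C(C)=C/C=C/C=C/C=C(C)/C=C2C=C(/C=C/[C@@]34O[C@]3(C)C[C@@H](O)CC4(C)C)C(=O)O/2)C(C)(C)C1 | target

**Summary**

Total step count: 20. Longest linear sequence: 9 steps (1 → 2 → 4 → 6 → 7 → 8 → 9 → 10 → 12 → 34; the arm 1 → 2 → 4 → 13 → 14 → 15 → 16 → 22 → 23 → 34 is equally long).

Steps most likely to fail:

1. Step 20. What may go wrong: loss of site selectivity in the first coupling (the C8–Br bond engaged by 23), destannylative homocoupling of 12, and scrambling of double-bond geometry once the heptaene sits at 50 °C with palladium. Fallback, setting out from 10, 23 and 32 and returning at 34: the two couplings are run as separate, isolated operations and the second one is moved from tin to boron. Bromide 33 is prepared from 32 and 23 as in the first stage and purified. Iodide 10 is mono-coupled with commercial (E)-1,2-bis(pinacolboryl)ethene (Pd(PPh3)4, aqueous K3PO4, THF, rt) to give the trienyl pinacol boronate F1. Compounds 33 and F1 are then joined at the same C8–C1' bond by a thallium-accelerated Suzuki–Miyaura coupling (Pd(PPh3)4, Tl2CO3, THF/H2O, 0 °C to rt), which should run at or below room temperature and give 34.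

2. Step 19. What may go wrong: poor Z/E control in the β-elimination, and addition–elimination of DBU or the amine base at the bromine-bearing vinylogous acyl positions of 27, 31 and 32, which would destroy the C8–Br handle. Fallback, setting out from 27 and returning at 32: the ring is built by alkyne lactonisation instead of aldol condensation. Colvin homologation of 27 (lithiated trimethylsilyldiazomethane, THF, -78 °C to rt) should give (1E)-1-bromo-2-methylbut-1-en-3-yne F2. (2E)-2,3-Diiodoprop-2-enoic acid F3 is made from propiolic acid and iodine. F3 and F2 are then combined under Pd(PPh3)4/CuI/Et3N in MeCN at rt: Sonogashira coupling at the β-iodide followed by 5-exo-dig attack of the carboxylate on the alkyne (anti addition, hence Z) should give 32 directly. This also bypasses step 18 and compound 29.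

3. Step 14. What may go wrong: slow addition of the bulky stannyl gem-dichromium reagent to the neopentyl-type α-epoxy aldehyde, so that reduction of the aldehyde and erosion of E selectivity take over. Fallback, setting out from 16 and returning at 22: olefination and C–Sn bond formation are separated. Takai iodo-olefination with the smaller iodoform-derived reagent (CHI3, CrCl2, THF, 0 °C) should give (1S,4S,6R)-4-[(tert-butyldimethylsilyl)oxy]-1-[(E)-2-iodoethenyl]-2,2,6-trimethyl-7-oxabicyclo[4.1.0]heptane F4. Palladium-catalysed stannylation of F4 with hexabutylditin (PdCl2(PPh3)2, THF, 50 °C) then gives 22.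

Further compounds
F1 | step 20 | (1R)-3,5,5-trimethyl-4-[(3E,5E,7E)-3-methyl-8-(4,4,5,5-tetramethyl-1,3,2-dioxaborolan-2-yl)octa-3,5,7-trien-1-yn-1-yl]cyclohex-3-en-1-yl acetate | CC(=O)O[C@@H]1CC(C)=C(C#C/C(C)=C/C=C/C=C/B2OC(C)(C)C(C)(C)O2)C(C)(C)C1
F2 | step 19 | (1E)-1-bromo-2-methylbut-1-en-3-yne | C#C/C(C)=C/Br
F3 | step 19 | (2E)-2,3-diiodoprop-2-enoic acid | OC(=O)/C(I)=C\I
F4 | step 14 | (1S,4S,6R)-4-[(tert-butyldimethylsilyl)oxy]-1-[(E)-2-iodoethenyl]-2,2,6-trimethyl-7-oxabicyclo[4.1.0]heptane | I/C=C/[C@@]12O[C@]1(C)C[C@@H](O[Si](C)(C)C(C)(C)C)CC2(C)C
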